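**Retrosynthetic overview**

Locants (germacranolide style): C8 lactone O–CH, C9 CH2, C10 (=C1, bears C14H2OH), C2, C3, C4 (bears C15H2OH), C5, C6 (O-angelate), C7 (ring fusion); lactone C11(=C13H2)–C12(=O).
Enabling feature: C6 is oxygenated, C4 lies 1,3 to it and an olefin starts at C1, so C1–C2–C3–C4–C5–C6 of the ten-membered ring is the retron of an oxy-Cope product; a temporary C1–C6 bond folds C1, C10, C9, C8, C7, C6 into a cyclohexane that already carries the lactone stereocentres C7/C8.
Endgame: C14 alcohol ⇐ conjugated enal ⇐ acetal; α-methylene lactone ⇐ lactol ⇐ C12 acetal + C8 OH; angelate ⇐ C6 alcohol ⇐ C6 ketone.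
Ten-membered ring ⇐ anionic oxy-Cope ring expansion of a trans-1-[(Z)-alkenyl]-2-vinylcyclohexanol (makes C3–C4, breaks C1–C6, sets C4); cyclohexanone ⇐ α-vinylation of a ketol from an organocatalytic Michael/aldol annulation of a β-keto ester (C1, C6, C7, C11, C12) with 4,4-dimethoxybut-2-enal (C8, C9, C10, C14), whose C10 stereocentre relays chirality to C7/C8 and is erased later.
Ring order: cyclohexane (step 5) → ten-membered carbocycle (step 10) → γ-lactone (steps 13–15).

Key step: step 10

Step 1
Reactants: 1 ethyl (Z)-3-iodoprop-2-enoate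
Product: 2 (Z)-3-iodoprop-2-en-1-ol
Conditions: i-Bu2AlH (2.2 equiv), CH2Cl2, −78 °C; aq. potassium sodium tartrate
Reagents that add atoms: none
Why: Ester-to-alcohol reduction by i-Bu2AlH at low temperature should leave the vinyl iodide and its (Z) geometry untouched.

Step 2
Reactants: 2 (Z)-3-iodoprop-2-en-1-ol
Product: 3 (Z)-1-iodo-3-(methoxymethoxy)prop-1-ene
Conditions: MOMCl, iPr2NEt, CH2Cl2, 0 °C → rt
Reagents that add atoms: chloromethyl methyl ether (MOMCl), COCCl
Why: O-alkylation (acetal protection) gives an ether that, unlike a silyl ether, cannot migrate to carbon in the derived (Z)-vinyllithium and is later cleaved together with the acetals.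

Step 3
Reactants: 4 benzeneselenenyl chloride; 5 ethyl vinyl ether
Product: 7 (phenylseleno)acetaldehyde, via diethyl acetal 6 (not isolated)
Conditions: EtOH, −20 °C → rt; then 1 M HCl, THF, rt
Reagents that add atoms: water, O
Why: Alkoxyselenation of the enol ether in ethanol (electrophilic addition through a seleniranium ion) gives acetal 6, and acid hydrolysis frees the aldehyde, a selenium-based vinyl cation equivalent.

Step 4
Reactants: 8 methyl 4,4-dimethoxybutanoate; 9 allyl acetate
Product: 11 allyl 6,6-dimethoxy-3-oxohexanoate, via lithium enolate 10 (not isolated)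
Conditions: LiN(i-Pr)2 (2.2 equiv), 9 (2.2 equiv), THF, −78 °C; then 8, −78 → −20 °C; aq. NH4Cl
Reagents that add atoms: none
Why: Crossed Claisen condensation: the preformed ester enolate acylates on the methyl ester and the second equivalent deprotonates the β-keto ester, which drives the condensation.

Step 5
Reactants: 11 allyl 6,6-dimethoxy-3-oxohexanoate; 12 (E)-4,4-dimethoxybut-2-enal
Product: 14 all-equatorial ketol allyl ester (1R,7S,8R,10S), via Michael adduct 13 (not isolated)
Conditions: (R)-α,α-bis[3,5-bis(trifluoromethyl)phenyl]prolinol trimethylsilyl ether (10 mol%), PhCO2H (10 mol%), toluene, rt; then 1,8-diazabicyclo[5.4.0]undec-7-ene (DBU, 20 mol%), 0 °C → rt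
Reagents that add atoms: none
Why: Iminium-ion catalysed Michael addition of the β-keto ester to the enal (the catalyst shields one face and sets C10 as S), then a reversible base-mediated 6-enolexo aldol (ketol) cyclisation of C7 onto C8 that should settle under thermodynamic control in the all-equatorial chair, so that C7 and C8 (trans) take their absolute configuration from C10.

Step 6
Reactants: 14 all-equatorial ketol allyl ester
Product: 16 ketol (7S,8R,10S), via β-keto acid 15 (not isolated)
Conditions: Pd(OAc)2 (5 mol%), PPh3, HCO2H, Et3N, THF, rt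
Reagents that add atoms: none
Why: Tsuji–Trost-type deallylation: zerovalent palladium formed in situ ionises the allyl ester, formate reduces the allyl unit to propene and the β-keto acid loses CO2 at room temperature under nearly neutral conditions that should spare the ketol and both acetals.

Step 7
Reactants: 16 ketol
Product: 17 C8 MOM ether of the ketol
Conditions: MOMCl, iPr2NEt, CH2Cl2, 0 °C → rt
Reagents that add atoms: chloromethyl methyl ether (MOMCl), COCCl
Why: O-alkylation of the equatorial C8 hydroxyl with an acetal group that cannot migrate to a neighbouring alkoxide and survives LiN(i-Pr)2, the organocerium reagent and KH.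

Step 8
Reactants: 17 C8 MOM ether of the ketol; 7 (phenylseleno)acetaldehyde
Product: 21 all-equatorial 1-vinyl ketone (1R,7S,8R,10S), via lithium enolate 18 (not isolated), via selenide aldolate 19 (not isolated), via selenide mesylate 20 (not isolated)
Conditions: LiN(i-Pr)2 (1.1 equiv), THF, −78 °C; 7; then MsCl, Et3N, −78 → 0 °C
Reagents that add atoms: none
Why: LiN(i-Pr)2 removes the less hindered C1 proton kinetically, the enolate adds to the aldehyde (aldol reaction) on the face anti to the C10 substituent so the new group is equatorial and trans to C10, and mesylation of the aldolate triggers anti elimination of PhSe and OMs through a seleniranium ion, unveiling the terminal vinyl group without conjugation.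

Step 9
Reactants: 21 all-equatorial 1-vinyl ketone; 3 (Z)-1-iodo-3-(methoxymethoxy)prop-1-ene
Product: 24 trans-1-[(Z)-alkenyl]-2-vinylcyclohexanol (1R,6R,7S,8R,10S), via alkenyllithium 22 (not isolated), via alkenylcerium dichloride 23 (not isolated)
Conditions: 3, t-BuLi (2 equiv), Et2O, −78 °C; CeCl3, THF, −78 °C; then 21, −78 °C; aq. NH4Cl
Reagents that add atoms: none
Why: Iodine–lithium exchange keeps the (Z) geometry, the weakly basic organocerium adds 1,2 to the easily enolised ketone, and equatorial attack (axial attack would force the oxygen to eclipse both equatorial α-substituents) should put the alkenyl group trans to the C1 vinyl and the C7 side chain, leaving the tertiary hydroxyl axial.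

Step 10
Reactants: 24 trans-1-[(Z)-alkenyl]-2-vinylcyclohexanol
Product: 27 (1E)-cyclodec-1-en-6-one (4R,7S,8R,10S), via potassium alkoxide 25 (not isolated), via potassium enolate 26 (not isolated)
Conditions: KH, 18-crown-6, THF, 0 → 25 °C; then −78 °C, aq. NH4Cl
Reagents that add atoms: none
Why: Deprotonation gives the potassium alkoxide, whose C3=C2–C1–C6–C5=C4 unit undergoes an alkoxide-accelerated [3,3]-sigmatropic shift (anionic oxy-Cope rearrangement) that forms the C3–C4 bond while the temporary C1–C6 bond breaks, giving the C5=C6 enolate that is protonated cold to the ketone. The closest known reaction type is the anionic oxy-Cope ring expansion of trans-1,2-dialkenylcyclohexanols to (E)-cyclodec-5-enones. The ten-membered ring (C1 to C10, with C2 and C3 from the vinyl group and C4 and C5 from the alkenyl group) is closed by a four-atom ring expansion through a six-membered chair transition state in which the new bond joins the two alkene termini, not by a direct end-to-end cyclisation. Because the cyclohexane holds the two alkenyl groups gauche and trans-diequatorial, the chair is strongly favoured over the boat; in it the (Z)-alkene places the CH2OMOM group pseudo-axial, so that the configurations of C1 and C6, both destroyed, are transferred to C4 (R), while the pseudo-equatorial ring bond at C1 gives the (E)-C1=C2 olefin and C7, C8 and C10 are untouched. The step needs the [3,3]-shift to outrun the [1,3]-shift, C1–C6 heterolysis and equilibration to the C6–C7 enolate (which would expel the C8 OMOM group); this should be secured by the crown-ether-separated alkoxide reacting at or below room temperature, by the absence of any other 1,5-diene (the C7 side chain is saturated) and by the cold quench of the regiodefined enolate.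

Step 11
Reactants: 27 (1E)-cyclodec-1-en-6-one
Product: 28 (6R)-alcohol (4R,6R,7R,8R,10S)
Conditions: (S)-1-methyl-3,3-diphenyltetrahydro-1H,3H-pyrrolo[1,2-c][1,3,2]oxazaborole [(S)-Me-CBS oxazaborolidine] (1 equiv), catecholborane, toluene, −78 → −40 °C
Reagents that add atoms: none
Why: Corey–Bakshi–Shibata reduction: the (S)-oxazaborolidine binds the ketone anti to the branched C7 side and should deliver hydride under reagent control to give the (6R) alcohol, while catecholborane at low temperature does not hydroborate the (E)-olefin.

Step 12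
Reactants: 28 (6R)-alcohol; 29 angelic acid
Product: 31 C6 angelate (4R,6R,7S,8R,10S), via mixed anhydride 30 (not isolated)
Conditions: 29, 2,4,6-trichlorobenzoyl chloride, Et3N, toluene, rt; then 28, 80 °C
Reagents that add atoms: none
Why: Yamaguchi esterification through the mixed anhydride without DMAP, conditions suited to acylating hindered secondary alcohols with angelic acid without (Z)→(E) isomerisation to the tiglate.

Step 13
Reactants: 31 C6 angelate
Product: 33 conjugated enal lactol (anomeric mixture at C12), via β,γ-unsaturated aldehyde lactol 32 (not isolated)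
Conditions: Me2BBr, CH2Cl2, −78 °C; aq. NaHCO3; then DBU (10 mol%), CH2Cl2, 0 °C
Reagents that add atoms: water, O
Why: Me2BBr cleaves MOM ethers and dimethyl acetals at −78 °C (acetal exchange to α-bromo ethers that hydrolyse on work-up), the C8 hydroxyl closes on the C12 aldehyde as the five-membered lactol, and DBU moves the β,γ-double bond into conjugation with the C14 aldehyde (which also takes that aldehyde out of any competing hemiacetal equilibrium) to give the thermodynamically preferred (E)-enal, whose ring-cis C1=C10 geometry is that of the target.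

Step 14
Reactants: 33 conjugated enal lactol
Product: 34 α-methylene lactol (anomeric mixture at C12)
Conditions: 37% aq. HCHO, pyrrolidine (10 mol%), EtCO2H (10 mol%), i-PrOH, 45 °C
Reagents that add atoms: formaldehyde, C=O
Why: Amine-catalysed α-methylenation of an aldehyde (Mannich condensation then β-elimination) should act only on the open hydroxy-aldehyde form of the lactol, since the enal has no α-hydrogen.

Step 15
Reactants: 34 α-methylene lactol
Product: 35 α-methylene lactone enal
Conditions: MnO2, CH2Cl2, rt
Reagents that add atoms: none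
Why: MnO2 oxidises the allylic hemiacetal to the α-methylene-γ-lactone (lactol oxidation) and should spare the saturated primary alcohol and the enal.

Step 16
Reactants: 35 α-methylene lactone enal
Product: 36 CNP0147777.1
Conditions: NaBH4, CeCl3·7H2O, MeOH, −78 °C
Reagents that add atoms: none
Why: Luche reduction should give fast 1,2-reduction of the enal at −78 °C without conjugate reduction of the α-methylene lactone or attack on the esters.

**Compound list** (stereodescriptors use the target locants given in the overview)

1 | ethyl (Z)-3-iodoprop-2-enoate | CCOC(=O)/C=C\I | starting material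
2 | (Z)-3-iodoprop-2-en-1-ol | OC/C=C\I | intermediate
3 | (Z)-1-iodo-3-(methoxymethoxy)prop-1-ene | COCOC/C=C\I | intermediate
4 | benzeneselenenyl chloride | Cl[Se]c1ccccc1 | starting material
5 | ethyl vinyl ether | C=COCC | starting material
6 | (phenylseleno)acetaldehyde diethyl acetal | CCOC(C[Se]c1ccccc1)OCC | intermediate
7 | (phenylseleno)acetaldehyde | O=CC[Se]c1ccccc1 | intermediate
8 | methyl 4,4-dimethoxybutanoate | COC(=O)CCC(OC)OC | starting material
9 | allyl acetate | CC(=O)OCC=C | starting material
10 | lithium enolate of allyl acetate | [Li+].[O-]C(=C)OCC=C | intermediate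
11 | allyl 6,6-dimethoxy-3-oxohexanoate | C=CCOC(=O)CC(=O)CCC(OC)OC | intermediate
12 | (E)-4,4-dimethoxybut-2-enal | COC(OC)/C=C/C=O | starting material
13 | Michael adduct: allyl 2-[(2S)-1,1-dimethoxy-4-oxobutan-2-yl]-6,6-dimethoxy-3-oxohexanoate (C1 epimers, C10 S) | O=CC[C@H](C(OC)OC)C(C(=O)OCC=C)C(=O)CCC(OC)OC | intermediate
14 | ketol ester: allyl (1R,7S,8R,10S)-10-(dimethoxymethyl)-7-(2,2-dimethoxyethyl)-8-hydroxy-6-oxocyclohexane-1-carboxylate, all four substituents equatorial | O=C1[C@@H](CC(OC)OC)[C@H](O)C[C@H](C(OC)OC)[C@H]1C(=O)OCC=C | intermediate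
15 | β-keto acid corresponding to 14 (same configurations) | O=C1[C@@H](CC(OC)OC)[C@H](O)C[C@H](C(OC)OC)[C@H]1C(=O)O | intermediate
16 | ketol: cyclohexanone (C6=O) with 7-(2,2-dimethoxyethyl), 8-hydroxy and 10-(dimethoxymethyl), all equatorial (7S,8R,10S) | O=C1[C@@H](CC(OC)OC)[C@H](O)C[C@H](C(OC)OC)C1 | intermediate
17 | C8 methoxymethyl ether of 16 (7S,8R,10S) | O=C1[C@@H](CC(OC)OC)[C@H](OCOC)C[C@H](C(OC)OC)C1 | intermediate
18 | lithium C1–C6 enolate of 17 | [Li+].[O-]C1=C[C@@H](C(OC)OC)C[C@@H](OCOC)[C@@H]1CC(OC)OC | intermediate
19 | lithium aldolate: 17 carrying a 1-oxido-2-(phenylseleno)ethyl group at C1 (equatorial; carbinol epimers) | O=C1[C@@H](CC(OC)OC)[C@H](OCOC)C[C@H](C(OC)OC)[C@H]1C([O-])C[Se]c1ccccc1.[Li+] | intermediate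
20 | mesylate of 19 (carbinol epimers) | O=C1[C@@H](CC(OC)OC)[C@H](OCOC)C[C@H](C(OC)OC)[C@H]1C(OS(C)(=O)=O)C[Se]c1ccccc1 | intermediate
21 | vinyl ketone: cyclohexanone (C6=O) with 1-vinyl, 7-(2,2-dimethoxyethyl), 8-(methoxymethoxy) and 10-(dimethoxymethyl), all equatorial (1R,7S,8R,10S) | O=C1[C@@H](CC(OC)OC)[C@H](OCOC)C[C@H](C(OC)OC)[C@H]1C=C | intermediate
22 | (Z)-3-(methoxymethoxy)prop-1-enyllithium | [Li]/C=C\COCOC | intermediate
23 | (Z)-3-(methoxymethoxy)prop-1-enylcerium dichloride | Cl[Ce](Cl)/C=C\COCOC | intermediate
24 | carbinol: 21 with C6 carrying an axial OH and an equatorial (Z)-3-(methoxymethoxy)prop-1-enyl group trans to the C1 vinyl (1R,6R,7S,8R,10S) | O[C@@]1(/C=C\COCOC)[C@@H](CC(OC)OC)[C@H](OCOC)C[C@H](C(OC)OC)[C@H]1C=C | intermediate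
25 | potassium alkoxide of 24 | [K+].[O-][C@@]1(/C=C\COCOC)[C@@H](CC(OC)OC)[C@H](OCOC)C[C@H](C(OC)OC)[C@H]1C=C | intermediate
26 | potassium C5=C6 enolate of 27 (ten-membered ring) | [K+].COCO[C@@H]1C[C@H](C(OC)OC)/C=C/C[C@@H](COCOC)/C=C(\[O-])[C@H]1CC(OC)OC | intermediate
27 | (1E,4R,7S,8R,10S)-cyclodec-1-en-6-one with 4-CH2OMOM, 7-(2,2-dimethoxyethyl), 8-OMOM and 10-(dimethoxymethyl) | COCO[C@@H]1C[C@H](C(OC)OC)/C=C/C[C@@H](COCOC)CC(=O)[C@H]1CC(OC)OC | intermediate
28 | (1E,4R,6R,7R,8R,10S)-cyclodec-1-en-6-ol, otherwise as 27 | COCO[C@@H]1C[C@H](C(OC)OC)/C=C/C[C@@H](COCOC)C[C@@H](O)[C@H]1CC(OC)OC | intermediate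
29 | angelic acid, (Z)-2-methylbut-2-enoic acid | C/C=C(/C)C(=O)O | starting material
30 | angelic 2,4,6-trichlorobenzoic anhydride | C/C=C(/C)C(=O)OC(=O)c1c(Cl)cc(Cl)cc1Cl | intermediate
31 | C6 angelate of 28 (1E,4R,6R,7S,8R,10S) | COCO[C@@H]1C[C@H](C(OC)OC)/C=C/C[C@@H](COCOC)C[C@@H](OC(=O)/C(C)=C\C)[C@H]1CC(OC)OC | intermediate
32 | β,γ-unsaturated aldehyde lactol: (1E)-olefin, 10-CHO, 15-OH, 6-O-angelate, C8–O–C12 lactol (anomers) | OC1O[C@@H]2C[C@H](C=O)/C=C/C[C@@H](CO)C[C@@H](OC(=O)/C(C)=C\C)[C@H]2C1 | intermediate
33 | conjugated enal lactol: 1(10)E enal (C9 and C2 cis), 15-OH, 6-O-angelate, C8–O–C12 lactol (anomers); 4R,6R,7S,8R | OC1O[C@@H]2C/C(C=O)=C\CC[C@@H](CO)C[C@@H](OC(=O)/C(C)=C\C)[C@H]2C1 | intermediate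
34 | α-methylene lactol: 33 with C11=C13H2 (anomers at C12) | C=C1C(O)O[C@@H]2C/C(C=O)=C\CC[C@@H](CO)C[C@@H](OC(=O)/C(C)=C\C)[C@@H]12 | intermediate
35 | α-methylene-γ-lactone enal (4R,6R,7R,8R) | C=C1C(=O)O[C@@H]2C/C(C=O)=C\CC[C@@H](CO)C[C@@H](OC(=O)/C(C)=C\C)[C@@H]12 | intermediate
36 | CNP0147777.1: (4R,6R,7R,8R)-6-angeloyloxy-14,15-dihydroxygermacra-1(10)E,11(13)-dien-12,8-olide | C=C1C(=O)O[C@@H]2C/C(CO)=C\CC[C@@H](CO)C[C@@H](OC(=O)/C(C)=C\C)[C@@H]12 | target

Total step count: 16. Longest linear sequence: 13 steps (steps 4 to 16, from 8 and 9); steps 1–2 and step 3 are side branches.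

**Steps most likely to fail**

Step 5. The ketol cyclisation may stall at the Michael adduct (the C7 methylene is not activated), run on to dehydration with loss of the C8 oxygen, or erode enantiopurity by retro-Michael reaction under base. Fallback, setting out from 11 and 12 and returning at 16: stop after the amine-catalysed Michael addition and isolate 13; remove the ester first (Pd(OAc)2, PPh3, HCO2H, Et3N) to give the keto aldehyde (S)-3-(dimethoxymethyl)-8,8-dimethoxy-5-oxooctanal F1; then close the ring by an L-proline-catalysed intramolecular 6-enolexo aldol reaction (enamine of the C6 ketone onto the C8 aldehyde), which should give ketol 16 directly.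

Step 10. The alkoxide may fragment by heterolysis of the C1–C6 bond instead of rearranging, the enolate may equilibrate and eliminate the C8 OMOM group, or the rearrangement may be slow because the CH2OMOM group must sit pseudo-axial. Fallback, setting out from 24 and returning at 27: silylate with N-(trimethylsilyl)imidazole to the trimethylsilyl ether of 24 F2, run the neutral thermal oxy-Cope rearrangement (o-dichlorobenzene, about 200 °C) through the same chair to the trimethylsilyl enol ether of 27 F3, and cleave it with K2CO3 in methanol to 27.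

Step 11. Hydride delivery to the flexible ten-membered ketone may show poor facial selectivity, or the (E)-olefin may attack the Lewis-acid-bound ketone across the ring. Fallback, setting out from 27 and returning at 31: reduce under chelation control (Zn(BH4)2, Et2O, −20 °C, zinc bridging the C6 carbonyl and the C8 MOM oxygen) to the C6 epimer, the (6S)-alcohol F4, and esterify it with angelic acid 29 under Mitsunobu conditions (PPh3, DIAD), which inverts C6 and gives 31.

Further compounds
F1 | step 5 | (S)-3-(dimethoxymethyl)-8,8-dimethoxy-5-oxooctanal | O=CC[C@H](C(OC)OC)CC(=O)CCC(OC)OC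
F2 | step 10 | trimethylsilyl ether of 24 | C[Si](C)(C)O[C@@]1(/C=C\COCOC)[C@@H](CC(OC)OC)[C@H](OCOC)C[C@H](C(OC)OC)[C@H]1C=C
F3 | step 10 | trimethylsilyl enol ether (C5=C6) of 27 | COCO[C@@H]1C[C@H](C(OC)OC)/C=C/C[C@@H](COCOC)/C=C(\O[Si](C)(C)C)[C@H]1CC(OC)OC
F4 | step 11 | (6S)-epimer of alcohol 28 | COCO[C@@H]1C[C@H](C(OC)OC)/C=C/C[C@@H](COCOC)C[C@H](O)[C@H]1CC(OC)OC
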